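**Retrosynthetic overview**
1. Andibenin B ⇐ C6 enol triflate ⇐ ring B opened at C7–C23: an intramolecular vinylogous aldol of ring A (a 4‑alkoxy‑dihydropyranone) onto a C22 acetyl group closes the last ring.
2. Acetyl‑bearing tetracycle ⇐ intramolecular Diels–Alder reaction of a phthalide‑derived cyclohexa‑2,4‑dienone with a tethered 1,3‑diene, forming the bicyclo[2.2.2]octenone and cyclopentane ring C together (bonds C10–C18 and C11–C12).
3. Dienone ⇐ enantioselective dearomative allylation (the new step; bond C19–C21, sets C19) of 5,7‑dihydroxy‑4,6‑dimethylphthalide with a dienyl carbonate.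
4. Dienyl carbonate ⇐ ethylene enyne metathesis of a propargylic carbonate; ring A ⇐ β‑keto ester dianion + acetone; everything from methyl hex‑5‑ynoate.
5. Ring order: D (butenolide, purchased) → A → bicyclo[2.2.2]octenone + C → B.

Assumption: carbons are labelled C1–C25 in the order they are written in the target SMILES (C7 spiro centre; C10, C12, C18, C19 core quaternary centres; C22 CH; C23 carbinol; C25 ketone); SEM = 2‑(trimethylsilyl)ethoxymethyl; the route is written for the Trost ligand enantiomer that gives the (4R) product in step 9; centres that are later destroyed or equilibrated are drawn without configuration.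

**Route**

Step 1
Reactants: 1 5,7‑dihydroxy‑4‑methylisobenzofuran‑1(3H)‑one
Product: 2 5,7‑dihydroxy‑4‑methyl‑6‑(morpholin‑4‑ylmethyl)isobenzofuran‑1(3H)‑one
Conditions: aq. CH2O, morpholine, EtOH, 70 °C
Reagents that add atoms: formaldehyde (C=O); morpholine (C1COCCN1)
Why: Phenolic Mannich reaction at the only free ring position, which lies between the two hydroxyl groups.

Step 2
Reactants: 2 5,7‑dihydroxy‑4‑methyl‑6‑(morpholin‑4‑ylmethyl)isobenzofuran‑1(3H)‑one
Product: 3 5,7‑dihydroxy‑4,6‑dimethylisobenzofuran‑1(3H)‑one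
Conditions: H2 (3 bar), 10% Pd/C, AcOH, EtOH, 60 °C
Reagents that add atoms: none
Why: Hydrogenolysis of the benzylic C–N bond of a phenolic Mannich base is a standard aryl‑methyl synthesis, and these mild conditions should spare the phthalide.

Step 3
Reactants: 4 methyl hex‑5‑ynoate
Product: 5 methyl 7‑hydroxyoct‑5‑ynoate
Conditions: Me2Zn, (S,S)‑ProPhenol (10 mol %), Ph3PO, toluene, 0 °C, slow addition of CH3CHO
Reagents that add atoms: acetaldehyde (CC=O)
Why: Zinc alkynylide addition to an aldehyde (ProPhenol‑type alkynylation) tolerates the ester; the new carbinol centre (C23) is destroyed in step 9, so either enantiomer serves.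

Step 4
Reactants: 5 methyl 7‑hydroxyoct‑5‑ynoate
Product: 6 methyl 9‑hydroxy‑3‑oxodec‑7‑ynoate
Conditions: MeOAc, LiN(iPr)2 (4 equiv), THF, −78 → −20 °C; aq. NH4Cl
Reagents that add atoms: methyl acetate (COC(C)=O)
Why: Crossed Claisen condensation of the lithium enolate of methyl acetate with the ester, driven by deprotonation of the β‑keto ester formed.

Step 5
Reactants: 6 methyl 9‑hydroxy‑3‑oxodec‑7‑ynoate
Product: 8 4‑hydroxy‑5‑(5‑hydroxyhex‑3‑yn‑1‑yl)‑6,6‑dimethyl‑5,6‑dihydro‑2H‑pyran‑2‑one, via acyclic aldol adduct 7 (not isolated)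
Conditions: LiN(iPr)2 (3.3 equiv), THF, −78 → 0 °C; acetone, −78 °C; then 0.2 M NaOH, rt; HCl to pH 2
Reagents that add atoms: acetone (CC(C)=O)
Why: Weiler‑type γ‑aldol addition of the β‑keto ester dianion to acetone, then lactonisation of the tertiary alkoxide onto the ester, builds ring A; the ring CH (C7) is a mixture that is re‑enolised in step 14.

Step 6
Reactants: 8 4‑hydroxy‑5‑(5‑hydroxyhex‑3‑yn‑1‑yl)‑6,6‑dimethyl‑5,6‑dihydro‑2H‑pyran‑2‑one
Product: 9 5‑(5‑hydroxyhex‑3‑yn‑1‑yl)‑6,6‑dimethyl‑4‑(SEM‑oxy)‑5,6‑dihydro‑2H‑pyran‑2‑one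
Conditions: SEMCl (1.05 equiv), iPr2NEt, CH2Cl2, −20 °C
Reagents that add atoms: 2‑(trimethylsilyl)ethoxymethyl chloride (C[Si](C)(C)CCOCCl)
Why: O‑alkylation of the acidic enol by a hard chloromethyl ether masks the 1,3‑dicarbonyl unit so it cannot act as a carbon nucleophile in step 9, and supplies a chelating group for step 14.

Step 7
Reactants: 9 5‑(5‑hydroxyhex‑3‑yn‑1‑yl)‑6,6‑dimethyl‑4‑(SEM‑oxy)‑5,6‑dihydro‑2H‑pyran‑2‑one
Product: 10 6‑[6,6‑dimethyl‑2‑oxo‑4‑(SEM‑oxy)‑5,6‑dihydro‑2H‑pyran‑5‑yl]hex‑3‑yn‑2‑yl methyl carbonate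
Conditions: ClCO2Me, pyridine, DMAP (cat.), CH2Cl2, 0 °C
Reagents that add atoms: methyl chloroformate (COC(Cl)=O)
Why: Routine acylation of the secondary propargylic alcohol to the carbonate leaving group.

Step 8
Reactants: 10 6‑[6,6‑dimethyl‑2‑oxo‑4‑(SEM‑oxy)‑5,6‑dihydro‑2H‑pyran‑5‑yl]hex‑3‑yn‑2‑yl methyl carbonate
Product: 11 6‑[6,6‑dimethyl‑2‑oxo‑4‑(SEM‑oxy)‑5,6‑dihydro‑2H‑pyran‑5‑yl]‑3,4‑dimethylidenehexan‑2‑yl methyl carbonate
Conditions: ethylene (1 atm), second‑generation Grubbs catalyst (5 mol %), toluene, 80 °C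
Reagents that add atoms: ethylene (C=C)
Why: Ethylene enyne cross‑metathesis turns the internal alkyne into a 2,3‑disubstituted buta‑1,3‑diene, creating the future C11 and C21 methylene carbons; the electron‑poor ring A alkene is inert.

Step 9
Reactants: 3 5,7‑dihydroxy‑4,6‑dimethylisobenzofuran‑1(3H)‑one; 11 dienyl methyl carbonate
Product: 12 (4R)‑4‑{2‑ethylidene‑3‑methylidene‑5‑[6,6‑dimethyl‑2‑oxo‑4‑(SEM‑oxy)‑5,6‑dihydro‑2H‑pyran‑5‑yl]pentyl}‑7‑hydroxy‑4,6‑dimethylisobenzofuran‑1,5(3H,4H)‑dione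
Conditions: Pd2(dba)3·CHCl3 (2.5 mol %), DACH‑phenyl Trost ligand (7.5 mol %, one antipode, selected for (4R)‑12), CH2Cl2/THF, 0 °C → rt
Reagents that add atoms: none
Why: Proposed new method: a zerovalent palladium–Trost ligand complex ionises the carbonate (losing CO2 and methoxide, which deprotonates the more acidic 5‑OH), and the planar phenolate attacks the unsubstituted terminus of the π‑allyl cation through C4 (ortho to O−, para to the chelated 7‑OH, the site electrophiles attack in oxidative dearomatisation of 2,4‑dihydroxy‑3,5‑dimethylaryl ketones), O‑allylation being reversible while the C‑allylated vinylogous acid is a sink; the chiral pocket selects one enantiotopic face and so sets the C19 quaternary centre; closest known reaction type: palladium‑catalysed asymmetric allylic dearomatisation of naphthols and dearomative Tsuji–Trost allylation of acylphloroglucinols.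

Step 10
Reactants: 12 dearomatised vinylogous acid
Product: 13 (4R)‑4‑{2‑ethylidene‑3‑methylidene‑5‑[6,6‑dimethyl‑2‑oxo‑4‑(SEM‑oxy)‑5,6‑dihydro‑2H‑pyran‑5‑yl]pentyl}‑4,6‑dimethyl‑1,5‑dioxo‑1,3,4,5‑tetrahydroisobenzofuran‑7‑yl trifluoromethanesulfonate
Conditions: PhNTf2, Et3N, DMAP (cat.), CH2Cl2, 0 °C
Reagents that add atoms: N‑phenylbis(trifluoromethanesulfonimide) (O=S(=O)(N(c1ccccc1)S(=O)(=O)C(F)(F)F)C(F)(F)F)
Why: Enol triflate formation at the only acidic hydroxyl (the C14 enol), which also turns the ring into an electron‑poor cyclohexa‑2,4‑dienone.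

Step 11
Reactants: 13 dienone triflate
Product: 15 tetracyclic Diels–Alder adduct with C22 ethylidene, via triflate cycloadduct 14 (not isolated)
Conditions: toluene (0.01 M), BHT, 110 °C; then Pd(OAc)2 (5 mol %), PPh3, HCO2H, Et3N, DMF, 40 °C
Reagents that add atoms: none
Why: Intramolecular Diels–Alder reaction of the cyclohexa‑2,4‑dienone with the terminal alkene of the tethered diene forms C10–C18 and C11–C12; the three‑atom tether allows addition only to the dienone face bearing C21, so C19 fixes C18, C12 and C10; palladium‑catalysed formate hydrogenolysis then removes the vinyl triflate.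

Step 12
Reactants: 15 tetracyclic Diels–Alder adduct with C22 ethylidene
Product: 16 C23 secondary alcohol
Conditions: BH3·THF (1.2 equiv), THF, 0 °C; then Me3NO·2H2O, 60 °C
Reagents that add atoms: trimethylamine N‑oxide (C[N+](C)(C)[O-])
Why: Anti‑Markovnikov hydroboration–oxidation of the only electron‑rich alkene puts oxygen on C23 and hydrogen on C22; both new centres are mixtures that converge later (C23 is oxidised in step 13, C22 equilibrates in step 14).

Step 13
Reactants: 16 C23 secondary alcohol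
Product: 17 C22 acetyl compound
Conditions: Dess–Martin periodinane, NaHCO3, CH2Cl2, rt
Reagents that add atoms: none
Why: Buffered Dess–Martin oxidation of a secondary alcohol to the methyl ketone.

Step 14
Reactants: 17 C22 acetyl compound
Product: 18 6‑(SEM‑oxy)andibenin B
Conditions: LiN(SiMe3)2 (1.3 equiv), LiCl, THF, −78 → −40 °C; AcOH, −78 °C
Reagents that add atoms: none
Why: Intramolecular vinylogous aldol addition (γ‑selective, as for 3‑alkoxy‑enoate dienolates) closes ring B between C7 and C23: C22 equilibrates through the ketone enolate and only the epimer with the acetyl group cis to C9 can cyclise, and a chair with the C23 methyl equatorial (an axial methyl would clash with C18) and lithium bridging the ketone oxygen and the C6 alkoxy group places C23–O cis to C6 and anti to C2, setting C7 and C23 as in the target.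

Step 15
Reactants: 18 6‑(SEM‑oxy)andibenin B
Product: 20 andibenin B 6‑trifluoromethanesulfonate, via free β‑keto lactone 19 (not isolated)
Conditions: Bu4NF (1.5 equiv), THF, 0 °C; then PhNTf2 (1.5 equiv), 0 °C → rt
Reagents that add atoms: N‑phenylbis(trifluoromethanesulfonimide) (O=S(=O)(N(c1ccccc1)S(=O)(=O)C(F)(F)F)C(F)(F)F)
Why: Fluoride cleaves the SEM enol ether (losing Me3SiF, ethylene and formaldehyde) and the resulting ammonium enolate is O‑triflated in the same flask; the tertiary alcohol does not react.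

Step 16
Reactants: 20 andibenin B 6‑trifluoromethanesulfonate
Product: 21 andibenin B
Conditions: Pd(OAc)2 (10 mol %), PPh3, HCO2H, Bu3N, DMF, 60 °C
Reagents that add atoms: none
Why: Palladium‑catalysed formate hydrogenolysis of the enol triflate gives the α,β‑unsaturated δ‑lactone of ring A without touching any stereocentre, completing the target.

**Compound list**
1 | 5,7‑dihydroxy‑4‑methylisobenzofuran‑1(3H)‑one | O=C1OCc2c(C)c(O)cc(O)c12 | starting material
2 | 5,7‑dihydroxy‑4‑methyl‑6‑(morpholin‑4‑ylmethyl)isobenzofuran‑1(3H)‑one | O=C1OCc2c(C)c(O)c(CN3CCOCC3)c(O)c12 | intermediate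
3 | 5,7‑dihydroxy‑4,6‑dimethylisobenzofuran‑1(3H)‑one | O=C1OCc2c(C)c(O)c(C)c(O)c12 | intermediate
4 | methyl hex‑5‑ynoate | COC(=O)CCCC#C | starting material
5 | methyl 7‑hydroxyoct‑5‑ynoate (carbinol unspecified) | COC(=O)CCCC#CC(C)O | intermediate
6 | methyl 9‑hydroxy‑3‑oxodec‑7‑ynoate | COC(=O)CC(=O)CCCC#CC(C)O | intermediate
7 | methyl 9‑hydroxy‑4‑(2‑hydroxypropan‑2‑yl)‑3‑oxodec‑7‑ynoate | COC(=O)CC(=O)C(CCC#CC(C)O)C(C)(C)O | intermediate
8 | 4‑hydroxy‑5‑(5‑hydroxyhex‑3‑yn‑1‑yl)‑6,6‑dimethyl‑5,6‑dihydro‑2H‑pyran‑2‑one (ring A, enol of the pyran‑2,4‑dione) | CC1(C)OC(=O)C=C(O)C1CCC#CC(C)O | intermediate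
9 | 5‑(5‑hydroxyhex‑3‑yn‑1‑yl)‑6,6‑dimethyl‑4‑{[2‑(trimethylsilyl)ethoxy]methoxy}‑5,6‑dihydro‑2H‑pyran‑2‑one | CC1(C)OC(=O)C=C(OCOCC[Si](C)(C)C)C1CCC#CC(C)O | intermediate
10 | 6‑[6,6‑dimethyl‑2‑oxo‑4‑(SEM‑oxy)‑5,6‑dihydro‑2H‑pyran‑5‑yl]hex‑3‑yn‑2‑yl methyl carbonate | CC1(C)OC(=O)C=C(OCOCC[Si](C)(C)C)C1CCC#CC(C)OC(=O)OC | intermediate
11 | 6‑[6,6‑dimethyl‑2‑oxo‑4‑(SEM‑oxy)‑5,6‑dihydro‑2H‑pyran‑5‑yl]‑3,4‑dimethylidenehexan‑2‑yl methyl carbonate | CC1(C)OC(=O)C=C(OCOCC[Si](C)(C)C)C1CCC(=C)C(=C)C(C)OC(=O)OC | intermediate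
12 | (4R)‑4‑{2‑ethylidene‑3‑methylidene‑5‑[6,6‑dimethyl‑2‑oxo‑4‑(SEM‑oxy)‑5,6‑dihydro‑2H‑pyran‑5‑yl]pentyl}‑7‑hydroxy‑4,6‑dimethylisobenzofuran‑1,5(3H,4H)‑dione | CC1(C)OC(=O)C=C(OCOCC[Si](C)(C)C)C1CCC(=C)C(=CC)C[C@@]2(C)C(=O)C(C)=C(O)C3=C2COC3=O | intermediate
13 | 7‑trifluoromethanesulfonate of 12 (4R) | CC1(C)OC(=O)C=C(OCOCC[Si](C)(C)C)C1CCC(=C)C(=CC)C[C@@]2(C)C(=O)C(C)=C(OS(=O)(=O)C(F)(F)F)C3=C2COC3=O | intermediate
14 | Diels–Alder adduct of 13: bicyclo[2.2.2]octenone fused to cyclopentane ring C and butenolide ring D, C14 triflate, C22 ethylidene, ring A on the C8–C9 chain | CC1(C)OC(=O)C=C(OCOCC[Si](C)(C)C)C1CC[C@@]12C[C@@]3(C)C(OS(=O)(=O)C(F)(F)F)=C4C(=O)OC[C@]41[C@@](C)(CC2=CC)C3=O | intermediate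
15 | same tetracycle with C14–H (C10, C12, C18, C19 as in the target; C22 ethylidene) | CC1(C)OC(=O)C=C(OCOCC[Si](C)(C)C)C1CC[C@@]12C[C@@]3(C)C=C4C(=O)OC[C@]41[C@@](C)(CC2=CC)C3=O | intermediate
16 | C23 secondary alcohol, C22–H (both unspecified) | CC1(C)OC(=O)C=C(OCOCC[Si](C)(C)C)C1CC[C@@]12C[C@@]3(C)C=C4C(=O)OC[C@]41[C@@](C)(CC2C(C)O)C3=O | intermediate
17 | C22 acetyl compound (ring B still open between C7 and C23) | CC1(C)OC(=O)C=C(OCOCC[Si](C)(C)C)C1CC[C@@]12C[C@@]3(C)C=C4C(=O)OC[C@]41[C@@](C)(CC2C(C)=O)C3=O | intermediate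
18 | 6‑(SEM‑oxy)andibenin B (all seven stereocentres as in the target) | CC1(C)OC(=O)C=C(OCOCC[Si](C)(C)C)[C@]12CC[C@@]13C[C@@]4(C)C=C5C(=O)OC[C@]51[C@@](C)(C[C@H]3[C@@]2(C)O)C4=O | intermediate
19 | 6‑hydroxyandibenin B (enol of the ring A β‑keto lactone) | CC1(C)OC(=O)C=C(O)[C@]12CC[C@@]13C[C@@]4(C)C=C5C(=O)OC[C@]51[C@@](C)(C[C@H]3[C@@]2(C)O)C4=O | intermediate
20 | andibenin B 6‑trifluoromethanesulfonate | CC1(C)OC(=O)C=C(OS(=O)(=O)C(F)(F)F)[C@]12CC[C@@]13C[C@@]4(C)C=C5C(=O)OC[C@]51[C@@](C)(C[C@H]3[C@@]2(C)O)C4=O | intermediate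
21 | andibenin B | CC1(C)OC(=O)C=C[C@]12CC[C@@]13C[C@@]4(C)C=C5C(=O)OC[C@]51[C@@](C)(C[C@H]3[C@@]2(C)O)C4=O | target

**Totals and risks**

Total step count: 16. Longest linear sequence: 14 steps (4 → 21, steps 3–16); steps 1–2 are a side branch joining at step 9.

The three steps most likely to fail:

Step 9 (the proposed new step). The risks are O‑allylation, attack at the carbon between the two hydroxyls instead of C4, and low enantioselectivity. The fallback sets out from 3 and 11 and comes back at 12. Achiral Tsuji–Trost conditions (Pd(PPh3)4, THF), reactivity established for dearomative C‑allylation of polyhydroxylated acylbenzenes, give the racemic allylation product F1. Its acidic enol is acylated with (S)‑naproxen chloride (Et3N, DMAP), and the diastereomeric enol esters are separated by chromatography or crystallisation to give the (4R) naproxen enol ester F2. K2CO3 in MeOH at 0 °C releases enantiopure 12.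

Step 14. The dienolate may lose the ring oxygen by β‑elimination (opening ring A), the methyl ketone is enolised in competition, and the C7 configuration relies on the chelate model. The fallback sets out from 17 and comes back at 19. Bu4NF removes the SEM group to give the free β‑keto lactone ketone F3. LiN(iPr)2 (3.2 equiv, THF, −78 → −20 °C) forms the 1,3‑dicarbonyl dianion, whose γ‑carbon (C7) adds to the ketone through a lithium‑bridged Zimmerman–Traxler chair (Weiler dianion aldol). This gives 19 directly, which is triflated with PhNTf2/Et3N to 20.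

Step 12. Borane may reduce the C25 ketone or the unsaturated lactones before it reaches the hindered ethylidene. The fallback sets out from 15 and comes back at 17. mCPBA (NaHCO3, CH2Cl2, 0 °C) epoxidises the only electron‑rich alkene to give the spiro‑epoxide F4. A Meinwald rearrangement (Bi(OTf)3 cat., CH2Cl2, 1,2‑hydride shift from C23 to C22) gives the methyl ketone 17, bypassing 16 and step 13.

Further compounds
F1 | step 9 | racemic 12 | CC1(C)OC(=O)C=C(OCOCC[Si](C)(C)C)C1CCC(=C)C(=CC)CC2(C)C(=O)C(C)=C(O)C3=C2COC3=O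
F2 | step 9 | (S)‑naproxen enol ester of (4R)‑12 | CC1(C)OC(=O)C=C(OCOCC[Si](C)(C)C)C1CCC(=C)C(=CC)C[C@@]2(C)C(=O)C(C)=C(OC(=O)[C@@H](C)c4ccc5cc(OC)ccc5c4)C3=C2COC3=O
F3 | step 14 | SEM‑free β‑keto lactone (enol form) of 17 | CC1(C)OC(=O)C=C(O)C1CC[C@@]12C[C@@]3(C)C=C4C(=O)OC[C@]41[C@@](C)(CC2C(C)=O)C3=O
F4 | step 12 | C22–C23 spiro‑epoxide of 15 | CC1(C)OC(=O)C=C(OCOCC[Si](C)(C)C)C1CC[C@@]12C[C@@]3(C)C=C4C(=O)OC[C@]41[C@@](C)(CC25OC5C)C3=O
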